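Start from late times, when Z has had the whole run to pass into J, and ask what the charge of L can pay for.

    Z → J (k1 = 0.056 min⁻¹, Ea1 = 88.0 kJ mol⁻¹)
    E + L → G + Z (k2 = 2.6 L mol⁻¹ min⁻¹, Ea2 = 44.0 kJ mol⁻¹)
    X + L → G + Q (k3 = 1.2 L mol⁻¹ min⁻¹, Ea3 = 55.0 kJ mol⁻¹)
    Q + L → G + E (k4 = 2.9 L mol⁻¹ min⁻¹, Ea4 = 40.0 kJ mol⁻¹)
    (constants at 20 °C)

| setting | noon | dusk | winter | summer |
|---|---|---|---|---|
| X | 0.050 M (fed, over 6.0 min) | 0.050 M | 0.050 M (fed, over 1.0 h) | 0.050 M |
| L | 0.0600 M | 0.0600 M | 0.0600 M | 0.0600 M (fed, over 1.0 h) |
| temperature | 20 °C | 20 °C | 20 °C |  |
| time | 5.0 h | 5.0 h | 5.0 h | 5.0 h |
| remark | all else is in the flask from the start; the feed brings no volume worth counting | everything together at the start | all else is in the flask from the start; the feed brings no volume worth counting | the addition at −10 °C, then warmed to 20 °C; the feed brings no volume worth counting |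

- the constants hold at 20 °C; other temperatures follow from the activation energies

* which flask leads in amount of J, in percent of the X charged ("all alike" within 1.5 percentage points) (noon / dusk / winter / summer / all alike)
* how much J is there at the end, in percent of the X charged: noon
* how much J is there at the end, in percent of the X charged: dusk
* how much J is there at the end, in percent of the X charged: winter
* how much J is there at the end, in percent of the X charged: summer

Take the half-life of Z, 12.4 min, which is shorter than the run of 300 min, and so count Z as J. Each J has then cost 3 L, each E 2, each Q one, so define the budget b, the L charged per X charged, 1.20, and write the ledger, in shares of the X charged, for a flask whose L is used up: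

c(Q) + 2 c(E) + 3 c(J) = b

This makes L the limiting reagent and gives a ceiling for J of

b/3 = 40.0%

But object at once: the ceiling needs every L to land on the last steps, and X takes up L more slowly than Q and E do, so those two compete for L while X is still there. Compute the objection for dusk. Every step that takes up L carries the same factor c(L), so time drops out and the frozen things are the ratios of the constants. Reckon along the exposure θ, the integral of c(L) over time, and try X left equal to the ceiling:

θ = 45.8 M·s
Q = 20.5%
E = 19.2%
J = 20.3%

The trial spends 1.20 L per X, which closes against b, so commit to 20.3% for dusk.

Doubt next whether L ends in time: even against that remnant of X its lifetime is 41.7 min, shorter than the run. Doubt then the feeds. Noon's feed lasts 0.432 lifetimes of X, below one, so treat noon as dusk. Winter's lasts 4.3, so X arrives into surplus L, the shared exposure fails, and expect J above dusk's yet under the ceiling, with no number from me. Summer has the same b, and I reckon no split for its cold feed.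

The forecast names winter, with 21.5% for noon, 20.3% for dusk, 27% for winter and 21.5% for summer, holding that “Feeding X slowly over an hour keeps L in excess over the early X and pushes it through to Z”.

The flasks give 20.6% for noon, 20.3% for dusk, 26.4% for winter and 20.7% for summer, so winter leads. Winter ends with 45.3% of X against dusk's 39.9%. Put the budget to work on winter, whose L stands at 0%: with Q at 15.7% and E at 12.6%, the ledger leaves 26.4% for J. Take the neighbour of dusk charged with 0.085 M of X, whose b is 0.706: with Q at 22.1% and E at 13.5%, the ledger leaves 7.17%, and that flask holds 7.16% of J.

The constants used here were set for the occasion; the result is computed.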